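The readings are simulated from invented constants, noise included.

Late in the earlier runs, the rate of target formation can be read as two separate slowings, and the first gives the number to carry.

| flask | substrate | gas | free catalyst | remark | time |
|---|---|---|---|---|---|
| teal | 0.013 M (fed, over 4.0 min) | 16 mM (held) | 25 µM | run made earlier |  |
| blue | 0.037 M (fed, over 4.0 min) | 16 mM (held) | 25 µM | run made earlier |  |
| midnight | 0.050 M (fed, over 4.0 min) | 16 mM (held) | 25 µM |  | 20 min |
| summer | 0.015 M | 16 mM | 25 µM | everything together at the start | 20 min |

- teal (time / min: target / %, substrate / %): 2.00: 8.3, 41.9; 5.00: 35.3, 63.9; 10.0: 64.0, 35.4; 15.0: 79.9, 19.6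
- blue (time / min: target / %, substrate / %): 1.00: 1.4, 23.2; 2.50: 7.3, 55.6; 6.00: 20.3, 80.1; 15.0: 40.1, 59.9

(each reading ± 0.3 percentage points)

1. the flask that ends with the higher amount of target, in percent of the substrate charged, or "neither" when 2 percentage points or less lies between them (midnight / summer / neither)
2. final target, as a percentage of the substrate charged, in midnight
3. final target, as a percentage of the substrate charged, in summer

- at the start none of reagent is dissolved
- the earlier runs were read with a standard deviation of 0.3 percentage points
- steps thought possible: catalyst intermediate B -> free catalyst + target; gas <-> reagent; substrate + catalyst intermediate A -> catalyst intermediate B; free catalyst <-> dormant form; reagent + free catalyst -> catalyst intermediate A; substrate -> decomposition product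
- percentages count the whole charge, also what has not yet gone in

1. Blue makes target at r_e = 1.37 mM min⁻¹ between 2.50 min and 6.00 min.

2. From 6.00 min to 15.0 min, blue makes target at 0.814 mM min⁻¹: this is the ceiling rate r_c, the steady late rate of target formation while substrate is plentiful. This reading is 0.594 of r_e.

3. Teal's tail is read as pseudo-first-order: from 10.0 min to 15.0 min, its substrate falls by a factor 0.554, so k_L = 0.118 min⁻¹. The two rates meet at a substrate level A* = r_c/k_L = 6.88 mM.

4. Midnight, reckoned here as following blue in absolute terms, holds 18.9 mM of target at 20 min, or 37.8%. Its substrate stays above A*.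

5. Summer, reckoned the same way, runs at r_c for 9.97 min, and its substrate then decays by a factor 0.305. That leaves 14.0% of its substrate, so this reckoning gives 86.0% of target.

The forecast says summer, with 38% (34% to 43%) for midnight and 90% (84% to 94%) for summer, on the view that “reagent accumulated early is used up”. For summer, the reckoning above stands below the forecast.

The flasks give summer as the higher: 37.6% in midnight and 81.3% in summer.

    catalyst intermediate B → free catalyst + target (k = 260 s⁻¹)
    gas ⇌ reagent, rate k2*(csat - [reagent]) (kL = 0.00467 s⁻¹)
    substrate + catalyst intermediate A → catalyst intermediate B (k = 191 L mol⁻¹ s⁻¹)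
    free catalyst ⇌ dormant form (K = 15.5, k = 0.0113 s⁻¹)
    reagent + free catalyst → catalyst intermediate A (k = 743 L mol⁻¹ s⁻¹)
    substrate → decomposition product (k = 1.11 × 10⁻⁶ s⁻¹)

Midnight makes target at 0.776 mM min⁻¹ over its second half, against the r_c of 0.814 mM min⁻¹ read from blue. A neighbouring flask, midnight with 0.030 M of substrate, takes the same reckoning with r_c: 18.9 mM of target is 63.0% of its charge. Its substrate is then reckoned to end at 11.1 mM, above A*. That neighbouring flask gives 59.0%, with 41% of its substrate left.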